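**Retrosynthetic overview**

1. The target is reached by acidic removal of three MOM ethers from the protected (S)-flavanone, which comes from the flavone by enantioselective copper hydride 1,4-reduction of C2=C3. The base-labile C2 centre is therefore set last but one.
2. The strategy rests on ring C, the γ-pyranone O1–C2–C3–C4–C4a–C8a. Its C4 is a carbonyl carbon bonded only to arene carbon C4a and to C3, so it enters as carbon monoxide between the iodine-bearing carbon of an o-iodophenol and phenylacetylene, which supplies C2, C3 and the 2-phenyl ring. C4a–C4, C4–C3 and O1–C2 form in one operation.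
3. The iodophenol comes from O-MOM capping of the adduct of a 4-hydroxy-2-pyranone with an o-quinone methide. The quinone methide precursor is made from 2,4,6-trihydroxybenzaldehyde by chelation-controlled bis-MOM protection, ortho-iodination and reduction, which places the free phenol between the iodide and the benzylic carbon.
4. The 6-ethyl-4-hydroxy-5-methyl-2-pyranone comes from 3-pentanone (as its silyl enol ether) and malonyl dichloride.
5. Ring order: α-pyranone first (step 2), then ring C of the flavone on the intact ring A (step 8). Ring A and the phenyl ring are bought.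

Key step: step 8

Remark (assumption): the sense of induction of the chiral copper hydride on this flavone is assumed. (S)-DTBM-SEGPHOS is written, and its antipode is to be used if a trial on 5,7-bis(methoxymethoxy)flavone shows hydride delivery to the Si face of C2.

**Route**

Step 1
Reactants: 1 pentan-3-one
Product: 2 trimethyl(pent-2-en-3-yloxy)silane (E/Z mixture)
Conditions: TMSOTf (1.1 equiv), Et3N (1.3 equiv), CH2Cl2, 0 °C
Reagents that add atoms: trimethylsilyl trifluoromethanesulfonate, C[Si](C)(C)OS(=O)(=O)C(F)(F)F
Why: Soft enolisation and O-silylation of a ketone is standard, and because the ketone is symmetrical only one constitution can form, its E/Z mixture being inconsequential since the geometry is lost in step 2.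

Step 2
Reactants: 2 trimethyl(pent-2-en-3-yloxy)silane, 3 malonyl dichloride
Product: 5 6-ethyl-4-hydroxy-5-methyl-2H-pyran-2-one, via diketo acid chloride 4 (not isolated)
Conditions: Et2O, −78 °C → rt; aqueous work-up
Reagents that add atoms: none
Why: Twofold acylation of a silyl enol ether by malonyl dichloride is a known route to 4-hydroxy-2-pyranones, in which C-acylation at the enol carbon (loss of TMSCl) gives 4 and the enol oxygen of its ethyl ketone then closes the lactone by O-acylation (loss of HCl).

Step 3
Reactants: 6 2,4,6-trihydroxybenzaldehyde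
Product: 7 2-hydroxy-4,6-bis(methoxymethoxy)benzaldehyde
Conditions: MOMCl (2.2 equiv), i-Pr2NEt (2.5 equiv), CH2Cl2, 0 °C → rt
Reagents that add atoms: chloromethyl methyl ether, COCCl
Why: Williamson-type O-alkylation caps the hydroxyl para to the formyl group and one of the two equivalent ortho hydroxyls, while the remaining ortho hydroxyl stays free because its hydrogen bond to the formyl oxygen lowers its nucleophilicity.

Step 4
Reactants: 7 2-hydroxy-4,6-bis(methoxymethoxy)benzaldehyde
Product: 8 2-hydroxy-3-iodo-4,6-bis(methoxymethoxy)benzaldehyde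
Conditions: BnMe3N+ ICl2− (1.05 equiv), NaHCO3 (2 equiv), CH2Cl2/MeOH, rt
Reagents that add atoms: benzyltrimethylammonium dichloroiodate, C[N+](C)(C)Cc1ccccc1.Cl[I-]Cl
Why: Electrophilic aromatic iodination with this buffered dichloroiodate is known, for chelated 2-hydroxy-4,6-dialkoxyaryl carbonyl compounds, to occur at C3 next to the hydrogen-bonded hydroxyl and not at C5 between the two ethers, and the hydrogencarbonate keeps the medium non-acidic for the MOM groups.

Step 5
Reactants: 8 2-hydroxy-3-iodo-4,6-bis(methoxymethoxy)benzaldehyde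
Product: 9 2-(hydroxymethyl)-6-iodo-3,5-bis(methoxymethoxy)phenol
Conditions: NaBH4 (0.6 equiv), THF/MeOH, −10 → 0 °C; pH 7 buffer work-up; used crude
Reagents that add atoms: none
Why: Borohydride reduction of the aldehyde gives the salicyl alcohol, and running it cold with a neutral work-up keeps the very electron-rich benzylic alcohol from ionising (which would lead to the cresol or to oligomers), the aryl iodide and the acetals being inert.

Step 6
Reactants: 9 2-(hydroxymethyl)-6-iodo-3,5-bis(methoxymethoxy)phenol, 5 6-ethyl-4-hydroxy-5-methyl-2H-pyran-2-one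
Product: 11 6-ethyl-4-hydroxy-3-{[2-hydroxy-3-iodo-4,6-bis(methoxymethoxy)phenyl]methyl}-5-methyl-2H-pyran-2-one, via o-quinone methide 10 (not isolated)
Conditions: 5 (2 equiv), 1,4-dioxane, 4 Å MS, 80 °C, slow addition of 9
Reagents that add atoms: none
Why: Thermal, weakly acid-assisted dehydration of the salicyl alcohol gives o-quinone methide 10 (stabilised by the two alkoxy groups ortho and para to the benzylic carbon), which is trapped by Michael addition of the nucleophilic C3 of the 4-hydroxypyranone with rearomatisation, the pyranone being too weak an acid to cleave MOM ethers and its excess suppressing self-condensation.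

Step 7
Reactants: 11 6-ethyl-4-hydroxy-3-{[2-hydroxy-3-iodo-4,6-bis(methoxymethoxy)phenyl]methyl}-5-methyl-2H-pyran-2-one
Product: 12 6-ethyl-3-{[2-hydroxy-3-iodo-4,6-bis(methoxymethoxy)phenyl]methyl}-4-(methoxymethoxy)-5-methyl-2H-pyran-2-one
Conditions: MOMCl (1.05 equiv), i-Pr2NEt (1.1 equiv), CH2Cl2, −20 → 0 °C
Reagents that add atoms: chloromethyl methyl ether, COCCl
Why: Chemoselective O-alkylation is expected because one equivalent of amine base ionises only the vinylogous carboxylic acid of the pyranone, which is far more acidic than the hindered phenol flanked by iodine and the benzylic carbon (an O2-alkylated isomer, if formed, would be deprotected to the same target).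

Step 8
Reactants: 12 6-ethyl-3-{[2-hydroxy-3-iodo-4,6-bis(methoxymethoxy)phenyl]methyl}-4-(methoxymethoxy)-5-methyl-2H-pyran-2-one, 13 carbon monoxide, 14 phenylacetylene
Product: 17 8-{[6-ethyl-4-(methoxymethoxy)-5-methyl-2-oxo-2H-pyran-3-yl]methyl}-5,7-bis(methoxymethoxy)-2-phenyl-4H-chromen-4-one, via ynone 15 (not isolated), via enaminone 16 (not isolated)
Conditions: PdCl2(dppf) (5 mol %), 14 (1.5 equiv), CO (10 bar), Et2NH (10 equiv), DMF, 80 °C
Reagents that add atoms: none
Why: Pd(0) inserts into the C–I bond of 12, CO insertion gives the aroyl–palladium species, and amine-assisted copper-free alkynylation with 14 followed by reductive elimination forms ynone 15, which makes C4a–C4 and C4–C3. Diethylamine then adds reversibly to the ynone to give β-amino enone 16, and the ortho phenol displaces the amine at the β-carbon, so that O1–C2 forms and the γ-pyranone ring closes in what is overall a 6-endo-dig cyclisation. The closest known reaction type is the palladium-catalysed carbonylative Sonogashira annulation of 2-iodophenols with terminal alkynes to flavones in secondary-amine media. No stereocentre is created. The step needs carbonylative instead of direct alkynylation, which CO pressure and the absence of copper secure for this electron-rich aryl–palladium, and 6-endo instead of 5-exo closure to the aurone, which the enaminone pathway secures by placing the leaving group on the β-carbon. Because only the hydroxyl between the iodide and the benzylic carbon is free while O5 and O7 are MOM ethers, the ring oxygen is necessarily the one flanked by the pyranonylmethyl-bearing carbon, so the 8-substitution follows from the substrate.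

Step 9
Reactants: 17 8-{[6-ethyl-4-(methoxymethoxy)-5-methyl-2-oxo-2H-pyran-3-yl]methyl}-5,7-bis(methoxymethoxy)-2-phenyl-4H-chromen-4-one
Product: 19 (2S)-8-{[6-ethyl-4-(methoxymethoxy)-5-methyl-2-oxo-2H-pyran-3-yl]methyl}-5,7-bis(methoxymethoxy)-2-phenyl-2,3-dihydro-4H-chromen-4-one, via silyl enol ether 18 (not isolated)
Conditions: Cu(OAc)2·H2O (5 mol %), (S)-DTBM-SEGPHOS (5.5 mol %), (EtO)2MeSiH (3 equiv), toluene/THF, 0 °C → rt; then aq. NH4Cl, THF, 0 °C
Reagents that add atoms: none
Why: Asymmetric copper hydride conjugate reduction (known for β,β-disubstituted enones and chromones) should deliver hydride under ligand control to the Re face of C2 and so set (S)-C2, the copper enolate being trapped by the silane as silyl enol ether 18 before the aryloxide can β-eliminate or the ketone be reduced, while the tetrasubstituted, donor-substituted double bonds of the α-pyranone are too hindered to react.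

Step 10
Reactants: 19 (2S)-8-{[6-ethyl-4-(methoxymethoxy)-5-methyl-2-oxo-2H-pyran-3-yl]methyl}-5,7-bis(methoxymethoxy)-2-phenyl-2,3-dihydro-4H-chromen-4-one
Product: 20 (2S)-8-[(6-ethyl-4-hydroxy-5-methyl-2-oxo-2H-pyran-3-yl)methyl]-5,7-dihydroxy-2-phenyl-2,3-dihydro-4H-chromen-4-one
Conditions: HCl (1.25 M in MeOH), THF, rt → 40 °C
Reagents that add atoms: none
Why: Acid-catalysed transacetalisation to methanol releases the two phenols and the pyranone enol as dimethoxymethane, and C2 should keep its configuration because ring opening to the chalcone (retro-oxa-Michael) is slow under mildly acidic, unlike basic, conditions.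

**Compound list**

1 | pentan-3-one | CCC(=O)CC | starting material
2 | trimethyl(pent-2-en-3-yloxy)silane (E/Z mixture) | CC=C(CC)O[Si](C)(C)C | intermediate
3 | malonyl dichloride | O=C(Cl)CC(Cl)=O | starting material
4 | 4-methyl-3,5-dioxoheptanoyl chloride (racemic, not isolated) | CCC(=O)C(C)C(=O)CC(Cl)=O | intermediate
5 | 6-ethyl-4-hydroxy-5-methyl-2H-pyran-2-one | CCc1oc(=O)cc(O)c1C | intermediate
6 | 2,4,6-trihydroxybenzaldehyde | O=Cc1c(O)cc(O)cc1O | starting material
7 | 2-hydroxy-4,6-bis(methoxymethoxy)benzaldehyde | O=Cc1c(O)cc(OCOC)cc1OCOC | intermediate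
8 | 2-hydroxy-3-iodo-4,6-bis(methoxymethoxy)benzaldehyde | O=Cc1c(O)c(I)c(OCOC)cc1OCOC | intermediate
9 | 2-(hydroxymethyl)-6-iodo-3,5-bis(methoxymethoxy)phenol | OCc1c(O)c(I)c(OCOC)cc1OCOC | intermediate
10 | 2-iodo-3,5-bis(methoxymethoxy)-6-methylidenecyclohexa-2,4-dien-1-one (not isolated) | C=C1C(=O)C(I)=C(OCOC)C=C1OCOC | intermediate
11 | 6-ethyl-4-hydroxy-3-{[2-hydroxy-3-iodo-4,6-bis(methoxymethoxy)phenyl]methyl}-5-methyl-2H-pyran-2-one | CCc1oc(=O)c(Cc2c(OCOC)cc(OCOC)c(I)c2O)c(O)c1C | intermediate
12 | 6-ethyl-3-{[2-hydroxy-3-iodo-4,6-bis(methoxymethoxy)phenyl]methyl}-4-(methoxymethoxy)-5-methyl-2H-pyran-2-one | CCc1oc(=O)c(Cc2c(OCOC)cc(OCOC)c(I)c2O)c(OCOC)c1C | intermediate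
13 | carbon monoxide | [C-]#[O+] | starting material
14 | phenylacetylene | C#Cc1ccccc1 | starting material
15 | 6-ethyl-3-{[2-hydroxy-4,6-bis(methoxymethoxy)-3-(3-phenylprop-2-ynoyl)phenyl]methyl}-4-(methoxymethoxy)-5-methyl-2H-pyran-2-one (not isolated) | CCc1oc(=O)c(Cc2c(OCOC)cc(OCOC)c(C(=O)C#Cc3ccccc3)c2O)c(OCOC)c1C | intermediate
16 | 3-{[3-[3-(diethylamino)-3-phenylprop-2-enoyl]-2-hydroxy-4,6-bis(methoxymethoxy)phenyl]methyl}-6-ethyl-4-(methoxymethoxy)-5-methyl-2H-pyran-2-one (alkene geometry not defined, not isolated) | CCc1oc(=O)c(Cc2c(OCOC)cc(OCOC)c(C(=O)C=C(N(CC)CC)c3ccccc3)c2O)c(OCOC)c1C | intermediate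
17 | 8-{[6-ethyl-4-(methoxymethoxy)-5-methyl-2-oxo-2H-pyran-3-yl]methyl}-5,7-bis(methoxymethoxy)-2-phenyl-4H-chromen-4-one | CCc1oc(=O)c(Cc2c(OCOC)cc(OCOC)c3c2oc(-c2ccccc2)cc3=O)c(OCOC)c1C | intermediate
18 | 3-{[(2S)-4-{[diethoxy(methyl)silyl]oxy}-5,7-bis(methoxymethoxy)-2-phenyl-2H-chromen-8-yl]methyl}-6-ethyl-4-(methoxymethoxy)-5-methyl-2H-pyran-2-one (not isolated) | CCc1oc(=O)c(Cc2c(OCOC)cc(OCOC)c3c2O[C@H](c2ccccc2)C=C3O[Si](C)(OCC)OCC)c(OCOC)c1C | intermediate
19 | (2S)-8-{[6-ethyl-4-(methoxymethoxy)-5-methyl-2-oxo-2H-pyran-3-yl]methyl}-5,7-bis(methoxymethoxy)-2-phenyl-2,3-dihydro-4H-chromen-4-one | CCc1oc(=O)c(Cc2c(OCOC)cc(OCOC)c3c2O[C@H](c2ccccc2)CC3=O)c(OCOC)c1C | intermediate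
20 | (2S)-8-[(6-ethyl-4-hydroxy-5-methyl-2-oxo-2H-pyran-3-yl)methyl]-5,7-dihydroxy-2-phenyl-2,3-dihydro-4H-chromen-4-one | CCc1oc(=O)c(Cc2c(O)cc(O)c3c2O[C@H](c2ccccc2)CC3=O)c(O)c1C | target

**Step count**

Total step count: 10. Longest linear sequence: 8 steps (steps 3–10, from 2,4,6-trihydroxybenzaldehyde 6 to 20).

**Steps most likely to fail**

Step 8. Oxidative addition at the doubly ortho-flanked, electron-rich C–I bond may be slow. Aminocarbonylation by diethylamine or hydrodeiodination could then overtake the alkynylative carbonylation, and prolonged heating with the secondary amine may erode the alkoxypyranone by addition–elimination. The fallback moves the annulation ahead of the pyranone. It sets out from 8, whose formyl group makes the ring less electron-rich and which tolerates forcing conditions (PdCl2(dppf), CO 13 at 20 bar, 14, neat Et2NH, 120 °C). This should give, through 2-hydroxy-4,6-bis(methoxymethoxy)-3-(3-phenylprop-2-ynoyl)benzaldehyde F1 (not isolated), 5,7-bis(methoxymethoxy)-4-oxo-2-phenyl-4H-chromene-8-carbaldehyde F2. Organocatalytic reductive alkylation of pyranone 5 with F2 (L-proline cat., Hantzsch ester, CH2Cl2, rt) then proceeds through the Knoevenagel alkylidene 3-{[5,7-bis(methoxymethoxy)-4-oxo-2-phenyl-4H-chromen-8-yl]methylidene}-6-ethyl-5-methyl-2H-pyran-2,4(3H)-dione F3 (not isolated). It gives 8-[(6-ethyl-4-hydroxy-5-methyl-2-oxo-2H-pyran-3-yl)methyl]-5,7-bis(methoxymethoxy)-2-phenyl-4H-chromen-4-one F4. Its single hydroxyl is capped with MOMCl/i-Pr2NEt, which comes back to the route at 17.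

Step 9. The doubly donor-substituted vinylogous ester may react sluggishly with the copper hydride, facial discrimination may be insufficient, or the copper enolate may expel the aryloxide (ring opening to the chalcone) before it is silylated. The fallback sets out from 17 and uses asymmetric hydrogenation with a chiral ruthenium–NHC catalyst, a reaction known for flavones. The catalyst is generated from [Ru(cod)(2-methylallyl)2], a chiral imidazolinium salt and KOt-Bu, and used under H2 pressure in toluene/n-hexane at rt. It reduces C2=C3 enantioselectively and, partly or wholly, C4=O, giving 6-ethyl-3-{[(2S)-4-hydroxy-5,7-bis(methoxymethoxy)-2-phenyl-3,4-dihydro-2H-chromen-8-yl]methyl}-4-(methoxymethoxy)-5-methyl-2H-pyran-2-one F5 (C4 epimers, possibly with some flavanone). Dess–Martin periodinane with NaHCO3 in CH2Cl2 re-oxidises C4 and comes back to the route at 19.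

Step 6. Ionisation of the salicyl alcohol may outrun its capture, so that the o-quinone methide is intercepted by the electron-rich ring of a second molecule (oligomerisation), or 9 may degrade during isolation after step 5. The fallback sets out from aldehyde 8 and bypasses 9. A three-component reductive alkylation of 8 with 5 and Hantzsch ester (L-proline cat., CH2Cl2 or EtOH, rt to 40 °C) proceeds through the Knoevenagel alkylidene 6-ethyl-3-{[2-hydroxy-3-iodo-4,6-bis(methoxymethoxy)phenyl]methylidene}-5-methyl-2H-pyran-2,4(3H)-dione F6 (not isolated). This is reduced in the flask by hydride transfer, which comes back to the route at 11.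

**Further compounds**

F1 | step 8 | 2-hydroxy-4,6-bis(methoxymethoxy)-3-(3-phenylprop-2-ynoyl)benzaldehyde | O=Cc1c(O)c(C(=O)C#Cc2ccccc2)c(OCOC)cc1OCOC
F2 | step 8 | 5,7-bis(methoxymethoxy)-4-oxo-2-phenyl-4H-chromene-8-carbaldehyde | O=Cc1c(OCOC)cc(OCOC)c2c1oc(-c1ccccc1)cc2=O
F3 | step 8 | 3-{[5,7-bis(methoxymethoxy)-4-oxo-2-phenyl-4H-chromen-8-yl]methylidene}-6-ethyl-5-methyl-2H-pyran-2,4(3H)-dione (alkene geometry not defined) | CCC1=C(C)C(=O)C(=Cc2c(OCOC)cc(OCOC)c3c2oc(-c2ccccc2)cc3=O)C(=O)O1
F4 | step 8 | 8-[(6-ethyl-4-hydroxy-5-methyl-2-oxo-2H-pyran-3-yl)methyl]-5,7-bis(methoxymethoxy)-2-phenyl-4H-chromen-4-one | CCc1oc(=O)c(Cc2c(OCOC)cc(OCOC)c3c2oc(-c2ccccc2)cc3=O)c(O)c1C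
F5 | step 9 | 6-ethyl-3-{[(2S)-4-hydroxy-5,7-bis(methoxymethoxy)-2-phenyl-3,4-dihydro-2H-chromen-8-yl]methyl}-4-(methoxymethoxy)-5-methyl-2H-pyran-2-one (C4 epimers) | CCc1oc(=O)c(Cc2c(OCOC)cc(OCOC)c3c2O[C@H](c2ccccc2)CC3O)c(OCOC)c1C
F6 | step 6 | 6-ethyl-3-{[2-hydroxy-3-iodo-4,6-bis(methoxymethoxy)phenyl]methylidene}-5-methyl-2H-pyran-2,4(3H)-dione (alkene geometry not defined) | CCC1=C(C)C(=O)C(=Cc2c(O)c(I)c(OCOC)cc2OCOC)C(=O)O1
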